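**Retrosynthetic overview**

1. End game: the propenal is made last from a 2-isopropenyl group by allylic C–H oxidation and MnO2. The (R)-1-(angeloyloxy)ethyl arm comes from catalyst-controlled reduction of the 5-acetyl group and angeloylation, and the C3 acetate from the C3 alcohol.
2. Key disconnection: both bonds to C2 of the dihydrofuran ring (C2–C3 and O1–C2) are cut in one operation. This leads to O-silylated 5-acetylsalicylaldehyde and a C2-symmetric chiral methallylsulfonium salt, joined in a formal [4+1] annulation through a trans-vinyl epoxide that the unmasked phenoxide O1 opens at C2.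
3. Enabling feature: C2 is bonded to the sp2 carbon of the propenyl unit, so C2 is allylic. It can be brought in as the carbanionic carbon of an allylic sulfonium ylide and is the activated epoxide terminus for O1; the 5-acetyl group on the benzene ring, para to O1 (C5 versus C7a), tempers the phenoxide so that the C3–O bond is not ionized.
4. Ring order: the benzene ring is bought; the dihydrofuran ring (O1, C2, C3, C3a, C7a) is the only ring made and is closed last, in step 5. C3 is set by the chiral sulfide, C2 is relayed from it, and the side-chain carbinol is set separately by catalyst control.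

Key step: step 5

Assumption: the ylide from (2R,5R)-2,5-dimethylthiolane is taken to add to this aldehyde with the sense recalled for its benzyl and methallyl analogues ((S,S)-configured trans-epoxides), which is not verified here; diol 3 is sold as both enantiomers, so the opposite sense would only change the choice of 3; 1 and 14 are taken as catalogue compounds.

**Route**

Step 1
Reactants: 1 5-acetyl-2-hydroxybenzaldehyde
Product: 2 5-acetyl-2-[(triisopropylsilyl)oxy]benzaldehyde
Conditions: iPr3SiCl, imidazole, DMF, 0 °C to rt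
Reagents that add atoms: chlorotriisopropylsilane, CC(C)[Si](Cl)(C(C)C)C(C)C
Why: O-silylation of the acidic phenol should be clean, and the bulky silyl ether masks O1 during the ylide addition and is the common silyl group least prone to shift between oxygens.

Step 2
Reactants: 3 (2S,5S)-hexane-2,5-diol
Product: 4 (2S,5S)-hexane-2,5-diyl dimethanesulfonate
Conditions: MsCl, Et3N, CH2Cl2, 0 °C
Reagents that add atoms: methanesulfonyl chloride, CS(=O)(=O)Cl
Why: Mesylation of both secondary alcohols breaks no bond to either stereocentre, so both stay (S).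

Step 3
Reactants: 4 (2S,5S)-hexane-2,5-diyl dimethanesulfonate
Product: 5 (2R,5R)-2,5-dimethylthiolane
Conditions: Na2S·9H2O, DMSO, rt to 50 °C; distillation
Reagents that add atoms: sodium sulfide, [Na+].[Na+].[S-2]
Why: Double SN2 thioetherification (intermolecular, then 5-exo-tet) inverts both centres, so the (S,S)-dimesylate should give the C2-symmetric (R,R)-sulfide.

Step 4
Reactants: 5 (2R,5R)-2,5-dimethylthiolane; 6 3-bromo-2-methylprop-1-ene (methallyl bromide)
Product: 7 (2R,5R)-2,5-dimethyl-1-(2-methylprop-2-en-1-yl)thiolan-1-ium tetrafluoroborate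
Conditions: NaBF4, CH2Cl2/H2O, rt
Reagents that add atoms: sodium tetrafluoroborate, [Na+].F[B-](F)(F)F
Why: S-alkylation of the sulfide by the allylic bromide, driven by exchange to the non-nucleophilic tetrafluoroborate, should give one sulfonium salt because the two sulfur lone pairs of the C2-symmetric thiolane are equivalent.

Step 5
Reactants: 7 (2R,5R)-2,5-dimethyl-1-(2-methylprop-2-en-1-yl)thiolan-1-ium tetrafluoroborate; 2 5-acetyl-2-[(triisopropylsilyl)oxy]benzaldehyde
Product: 11 1-[(2R,3S)-3-hydroxy-2-(prop-1-en-2-yl)-2,3-dihydro-1-benzofuran-5-yl]ethanone, via sulfonium ylide 8 (not isolated), via trans-vinyl epoxide 9 (not isolated), via ammonium phenoxide 10 (not isolated)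
Conditions: 7 (1.10 equiv), KN(SiMe3)2 (1.05 equiv), THF, −78 °C; then 2, −78 to −40 °C; then Bu4NF, THF, −40 to 0 °C; aq. NH4Cl
Reagents that add atoms: none
Why: Ylide 8, formed by deprotonation of 7 at the allylic S–CH2, should add through its α-carbon to the aldehyde of 2 to give an anti-betaine that closes (3-exo-tet, loss of sulfide 5) to the trans-vinyl epoxide 9; fluoride then frees phenoxide 10, whose O1 opens the epoxide at the allylic carbon with inversion, so that C2–C3 and O1–C2 are both made in one flask as a formal [4+1] annulation. The closest known reaction types are the asymmetric sulfur-ylide (Corey–Chaykovsky) epoxidation of aromatic aldehydes with C2-symmetric thiolanium allyl ylides and the sulfur-ylide annulation of salicylaldehydes to 2,3-dihydrobenzofuran-3-ols. The dihydrofuran ring closes by 5-endo-tet epoxide opening (intramolecular SN2 at C2); attack of O1 at C3 would give a four-membered ring and SN2' attack a seven-membered one. C3 is set by the chiral sulfonium group (face selection in betaine formation, expected to give the (2S,3S)-epoxide), and C2 is relayed from it, since a trans epoxide opened with inversion at C2 gives the 2,3-trans (2R,3S) product. The step needs aldehyde-over-ketone selectivity (the ketone is para to the silyloxy donor and the ylide is kept near one equivalent), SN2 opening at C2 in place of C3–O ionization (C2 is allylic, and the 5-acetyl group para to O1 makes the phenoxide a weak push toward an ortho-quinone methide), and epoxide closure before any O-to-O silyl shift (bulky triisopropylsilyl group, −78 °C).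

Step 6
Reactants: 11 1-[(2R,3S)-3-hydroxy-2-(prop-1-en-2-yl)-2,3-dihydro-1-benzofuran-5-yl]ethanone
Product: 12 (2R,3S)-5-acetyl-2-(prop-1-en-2-yl)-2,3-dihydro-1-benzofuran-3-yl acetate
Conditions: Ac2O, pyridine, 4-(dimethylamino)pyridine (cat.), CH2Cl2, 0 °C to rt
Reagents that add atoms: acetic anhydride, CC(=O)OC(C)=O
Why: Nucleophile-catalysed O-acetylation of the secondary C3 alcohol under basic, non-ionizing conditions should leave the benzylic C3–O bond and C2 untouched.

Step 7
Reactants: 12 (2R,3S)-5-acetyl-2-(prop-1-en-2-yl)-2,3-dihydro-1-benzofuran-3-yl acetate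
Product: 13 (2R,3S)-5-[(1R)-1-hydroxyethyl]-2-(prop-1-en-2-yl)-2,3-dihydro-1-benzofuran-3-yl acetate
Conditions: (S)-1-methyl-3,3-diphenyltetrahydro-1H,3H-pyrrolo[1,2-c][1,3,2]oxazaborole (0.2 equiv), catecholborane, toluene, −78 to −40 °C; MeOH, pH 7 buffer
Reagents that add atoms: none
Why: In this Corey–Bakshi–Shibata reduction the (S)-oxazaborolidine should deliver hydride to the face of the aryl methyl ketone that gives the (R)-carbinol under catalyst control (the remote ring centres exert no bias), while catecholborane at low temperature should spare the isopropenyl alkene and the acetate.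

Step 8
Reactants: 13 (2R,3S)-5-[(1R)-1-hydroxyethyl]-2-(prop-1-en-2-yl)-2,3-dihydro-1-benzofuran-3-yl acetate; 14 (2Z)-2-methylbut-2-enoic anhydride (angelic anhydride)
Product: 16 (1R)-1-[(2R,3S)-3-acetoxy-2-(prop-1-en-2-yl)-2,3-dihydro-1-benzofuran-5-yl]ethyl (2Z)-2-methylbut-2-enoate, via lithium alkoxide 15 (not isolated)
Conditions: LiN(SiMe3)2 (1.0 equiv), THF, −78 °C; then 14, −78 to −30 °C; aq. NH4Cl
Reagents that add atoms: none
Why: Acylation of a pre-formed lithium alkoxide by the symmetrical anhydride at low temperature (no amine catalyst, no acyl chloride) should transfer the angeloyl group without Z-to-E isomerization and with retention at the carbinol, because the C–O bond is not broken.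

Step 9
Reactants: 16 (1R)-1-[(2R,3S)-3-acetoxy-2-(prop-1-en-2-yl)-2,3-dihydro-1-benzofuran-5-yl]ethyl (2Z)-2-methylbut-2-enoate
Product: 17 (1R)-1-[(2R,3S)-3-acetoxy-2-(3-hydroxyprop-1-en-2-yl)-2,3-dihydro-1-benzofuran-5-yl]ethyl (2Z)-2-methylbut-2-enoate
Conditions: SeO2 (0.3 equiv), tBuOOH, CH2Cl2, rt
Reagents that add atoms: tert-butyl hydroperoxide, CC(C)(C)OO; selenium dioxide (oxygen carrier), O=[Se]=O
Why: Riley-type allylic oxidation (ene reaction, then [2,3]-sigmatropic shift) should hydroxylate the methyl group of the electron-rich 1,1-disubstituted alkene, the electron-poor angelate double bond should not react, and any aldehyde 18 formed early converges in step 10.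

Step 10
Reactants: 17 (1R)-1-[(2R,3S)-3-acetoxy-2-(3-hydroxyprop-1-en-2-yl)-2,3-dihydro-1-benzofuran-5-yl]ethyl (2Z)-2-methylbut-2-enoate
Product: 18 (1R)-1-[(2R,3S)-3-acetoxy-2-(3-oxoprop-1-en-2-yl)-2,3-dihydro-1-benzofuran-5-yl]ethyl (2Z)-2-methylbut-2-enoate
Conditions: MnO2 (activated, excess), CH2Cl2, rt
Reagents that add atoms: none
Why: MnO2 oxidation of the primary allylic alcohol to the enal is neutral, no other oxidizable alcohol is present and no stereocentre is touched.

**Compound list**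

1 | 5-acetyl-2-hydroxybenzaldehyde | CC(=O)c1ccc(O)c(C=O)c1 | starting material
2 | 5-acetyl-2-[(triisopropylsilyl)oxy]benzaldehyde | CC(=O)c1ccc(O[Si](C(C)C)(C(C)C)C(C)C)c(C=O)c1 | intermediate
3 | (2S,5S)-hexane-2,5-diol | C[C@H](O)CC[C@H](C)O | starting material
4 | (2S,5S)-hexane-2,5-diyl dimethanesulfonate | C[C@H](OS(C)(=O)=O)CC[C@H](C)OS(C)(=O)=O | intermediate
5 | (2R,5R)-2,5-dimethylthiolane | C[C@@H]1CC[C@@H](C)S1 | intermediate
6 | 3-bromo-2-methylprop-1-ene (methallyl bromide) | C=C(C)CBr | starting material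
7 | (2R,5R)-2,5-dimethyl-1-(2-methylprop-2-en-1-yl)thiolan-1-ium tetrafluoroborate | C[C@@H]1CC[C@@H](C)[S+]1CC(C)=C.F[B-](F)(F)F | intermediate
8 | (2R,5R)-2,5-dimethylthiolan-1-ium-1-yl 2-methylprop-2-en-1-ide (sulfonium ylide) | C[C@@H]1CC[C@@H](C)[S+]1[CH-]C(C)=C | intermediate
9 | 1-{3-[(2S,3S)-3-(prop-1-en-2-yl)oxiran-2-yl]-4-[(triisopropylsilyl)oxy]phenyl}ethanone | CC(=O)c1ccc(O[Si](C(C)C)(C(C)C)C(C)C)c(c1)[C@@H]1O[C@H]1C(C)=C | intermediate
10 | tetrabutylammonium 4-acetyl-2-[(2S,3S)-3-(prop-1-en-2-yl)oxiran-2-yl]phenolate | CC(=O)c1ccc([O-])c(c1)[C@@H]1O[C@H]1C(C)=C.CCCC[N+](CCCC)(CCCC)CCCC | intermediate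
11 | 1-[(2R,3S)-3-hydroxy-2-(prop-1-en-2-yl)-2,3-dihydro-1-benzofuran-5-yl]ethanone | C=C(C)[C@H]1Oc2ccc(C(C)=O)cc2[C@@H]1O | intermediate
12 | (2R,3S)-5-acetyl-2-(prop-1-en-2-yl)-2,3-dihydro-1-benzofuran-3-yl acetate | C=C(C)[C@H]1Oc2ccc(C(C)=O)cc2[C@@H]1OC(C)=O | intermediate
13 | (2R,3S)-5-[(1R)-1-hydroxyethyl]-2-(prop-1-en-2-yl)-2,3-dihydro-1-benzofuran-3-yl acetate | C=C(C)[C@H]1Oc2ccc([C@@H](C)O)cc2[C@@H]1OC(C)=O | intermediate
14 | (2Z)-2-methylbut-2-enoic anhydride (angelic anhydride) | C/C=C(/C)C(=O)OC(=O)/C(C)=C\C | starting material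
15 | lithium (1R)-1-[(2R,3S)-3-acetoxy-2-(prop-1-en-2-yl)-2,3-dihydro-1-benzofuran-5-yl]ethanolate | C=C(C)[C@H]1Oc2ccc([C@@H](C)[O-])cc2[C@@H]1OC(C)=O.[Li+] | intermediate
16 | (1R)-1-[(2R,3S)-3-acetoxy-2-(prop-1-en-2-yl)-2,3-dihydro-1-benzofuran-5-yl]ethyl (2Z)-2-methylbut-2-enoate | C=C(C)[C@H]1Oc2ccc([C@@H](C)OC(=O)/C(C)=C\C)cc2[C@@H]1OC(C)=O | intermediate
17 | (1R)-1-[(2R,3S)-3-acetoxy-2-(3-hydroxyprop-1-en-2-yl)-2,3-dihydro-1-benzofuran-5-yl]ethyl (2Z)-2-methylbut-2-enoate | C=C(CO)[C@H]1Oc2ccc([C@@H](C)OC(=O)/C(C)=C\C)cc2[C@@H]1OC(C)=O | intermediate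
18 | (1R)-1-[(2R,3S)-3-acetoxy-2-(3-oxoprop-1-en-2-yl)-2,3-dihydro-1-benzofuran-5-yl]ethyl (2Z)-2-methylbut-2-enoate | C=C(C=O)[C@H]1Oc2ccc([C@@H](C)OC(=O)/C(C)=C\C)cc2[C@@H]1OC(C)=O | target

**Step count**

Total step count: 10.
Longest linear sequence: 9 steps (steps 2, 3, 4, 5, 6, 7, 8, 9, 10, from diol 3); from aldehyde 1 the sequence is 7 steps (steps 1, 5, 6, 7, 8, 9, 10).

**Steps most likely to fail**

Step 5. What may go wrong: poor facial or anti/syn selectivity in the ylide addition (erosion of enantiomeric purity, cis-epoxide), or an O-to-O silyl shift in the betaine that lets O1 displace the sulfonium group directly and so reverses the C2/C3 relationship. The fallback sets out from 2 and comes back at 12; it makes the ring without a chiral reagent and takes the enantiocontrol from an enzyme. Thiolane, 6 and NaBF4 would give 1-(2-methylprop-2-en-1-yl)thiolan-1-ium tetrafluoroborate F1. KN(SiMe3)2 in THF at −78 °C would convert it into thiolan-1-ium-1-yl 2-methylprop-2-en-1-ide F2, which with 2 should give racemic trans-1-{3-[3-(prop-1-en-2-yl)oxiran-2-yl]-4-[(triisopropylsilyl)oxy]phenyl}ethanone F3. Bu4NF should then give racemic tetrabutylammonium 4-acetyl-2-[trans-3-(prop-1-en-2-yl)oxiran-2-yl]phenolate F4, which cyclizes to racemic trans-1-[3-hydroxy-2-(prop-1-en-2-yl)-2,3-dihydro-1-benzofuran-5-yl]ethanone F5. A lipase-catalysed kinetic resolution (Candida antarctica lipase B, vinyl acetate, tBuOMe, rt) should acetylate the (2R,3S)-enantiomer preferentially, because its carbinol carries the aryl ring as the large and C2 as the medium substituent in the arrangement such lipases acylate fastest. This gives 12 directly; the slow-reacting enantiomer stays as the alcohol and is separated.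

Step 9. What may go wrong: ionization of the para-alkoxybenzylic angelate or of the C3 acetate by the acidic selenium species, loss of the Z geometry of the angelate, or stalling that forces harsher conditions. The fallback sets out from 12 and comes back at 17; it moves the C–H oxidation to a stage with no angelate and carries the new hydroxyl as a silyl ether. The same SeO2/tBuOOH oxidation applied to 12 should give (2R,3S)-5-acetyl-2-(3-hydroxyprop-1-en-2-yl)-2,3-dihydro-1-benzofuran-3-yl acetate F6. tBuMe2SiCl and imidazole in DMF would give (2R,3S)-5-acetyl-2-{3-[(tert-butyldimethylsilyl)oxy]prop-1-en-2-yl}-2,3-dihydro-1-benzofuran-3-yl acetate F7. The reduction of step 7 should give (2R,3S)-2-{3-[(tert-butyldimethylsilyl)oxy]prop-1-en-2-yl}-5-[(1R)-1-hydroxyethyl]-2,3-dihydro-1-benzofuran-3-yl acetate F8. LiN(SiMe3)2 would convert it into lithium (1R)-1-[(2R,3S)-3-acetoxy-2-{3-[(tert-butyldimethylsilyl)oxy]prop-1-en-2-yl}-2,3-dihydro-1-benzofuran-5-yl]ethanolate F9, which with 14 should give (1R)-1-[(2R,3S)-3-acetoxy-2-{3-[(tert-butyldimethylsilyl)oxy]prop-1-en-2-yl}-2,3-dihydro-1-benzofuran-5-yl]ethyl (2Z)-2-methylbut-2-enoate F10. HF·pyridine buffered with pyridine in THF at 0 °C should then release 17.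

Step 8. What may go wrong: Z-to-E isomerization of the angeloyl group during acyl transfer (tiglate formation), or acetyl scrambling by the alkoxide. The fallback sets out from 13 and comes back at 16; it builds the Z-alkene only after the ester bond exists. Steglich esterification of 13 with 2-[bis(2,2,2-trifluoroethoxy)phosphoryl]propanoic acid (N,N'-dicyclohexylcarbodiimide, 4-(dimethylamino)pyridine cat., CH2Cl2, 0 °C) should give (1R)-1-[(2R,3S)-3-acetoxy-2-(prop-1-en-2-yl)-2,3-dihydro-1-benzofuran-5-yl]ethyl 2-[bis(2,2,2-trifluoroethoxy)phosphoryl]propanoate F11. KN(SiMe3)2 with 18-crown-6 in THF at −78 °C would give potassium 1-{(1R)-1-[(2R,3S)-3-acetoxy-2-(prop-1-en-2-yl)-2,3-dihydro-1-benzofuran-5-yl]ethoxy}-2-[bis(2,2,2-trifluoroethoxy)phosphoryl]-1-oxopropan-2-ide F12. Acetaldehyde should then give 16 by a Z-selective Still–Gennari olefination.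

Further compounds

F1 | step 5 | 1-(2-methylprop-2-en-1-yl)thiolan-1-ium tetrafluoroborate | C=C(C)C[S+]1CCCC1.F[B-](F)(F)F
F2 | step 5 | thiolan-1-ium-1-yl 2-methylprop-2-en-1-ide | C=C(C)[CH-][S+]1CCCC1
F3 | step 5 | racemic trans-1-{3-[3-(prop-1-en-2-yl)oxiran-2-yl]-4-[(triisopropylsilyl)oxy]phenyl}ethanone | CC(=O)c1ccc(O[Si](C(C)C)(C(C)C)C(C)C)c(c1)[C@@H]1O[C@H]1C(C)=C.CC(=O)c1ccc(O[Si](C(C)C)(C(C)C)C(C)C)c(c1)[C@H]1O[C@@H]1C(C)=C
F4 | step 5 | racemic tetrabutylammonium 4-acetyl-2-[trans-3-(prop-1-en-2-yl)oxiran-2-yl]phenolate | CC(=O)c1ccc([O-])c(c1)[C@@H]1O[C@H]1C(C)=C.CC(=O)c1ccc([O-])c(c1)[C@H]1O[C@@H]1C(C)=C.CCCC[N+](CCCC)(CCCC)CCCC.CCCC[N+](CCCC)(CCCC)CCCC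
F5 | step 5 | racemic trans-1-[3-hydroxy-2-(prop-1-en-2-yl)-2,3-dihydro-1-benzofuran-5-yl]ethanone | C=C(C)[C@H]1Oc2ccc(C(C)=O)cc2[C@@H]1O.C=C(C)[C@@H]1Oc2ccc(C(C)=O)cc2[C@H]1O
F6 | step 9 | (2R,3S)-5-acetyl-2-(3-hydroxyprop-1-en-2-yl)-2,3-dihydro-1-benzofuran-3-yl acetate | C=C(CO)[C@H]1Oc2ccc(C(C)=O)cc2[C@@H]1OC(C)=O
F7 | step 9 | (2R,3S)-5-acetyl-2-{3-[(tert-butyldimethylsilyl)oxy]prop-1-en-2-yl}-2,3-dihydro-1-benzofuran-3-yl acetate | C=C(CO[Si](C)(C)C(C)(C)C)[C@H]1Oc2ccc(C(C)=O)cc2[C@@H]1OC(C)=O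
F8 | step 9 | (2R,3S)-2-{3-[(tert-butyldimethylsilyl)oxy]prop-1-en-2-yl}-5-[(1R)-1-hydroxyethyl]-2,3-dihydro-1-benzofuran-3-yl acetate | C=C(CO[Si](C)(C)C(C)(C)C)[C@H]1Oc2ccc([C@@H](C)O)cc2[C@@H]1OC(C)=O
F9 | step 9 | lithium (1R)-1-[(2R,3S)-3-acetoxy-2-{3-[(tert-butyldimethylsilyl)oxy]prop-1-en-2-yl}-2,3-dihydro-1-benzofuran-5-yl]ethanolate | C=C(CO[Si](C)(C)C(C)(C)C)[C@H]1Oc2ccc([C@@H](C)[O-])cc2[C@@H]1OC(C)=O.[Li+]
F10 | step 9 | (1R)-1-[(2R,3S)-3-acetoxy-2-{3-[(tert-butyldimethylsilyl)oxy]prop-1-en-2-yl}-2,3-dihydro-1-benzofuran-5-yl]ethyl (2Z)-2-methylbut-2-enoate | C=C(CO[Si](C)(C)C(C)(C)C)[C@H]1Oc2ccc([C@@H](C)OC(=O)/C(C)=C\C)cc2[C@@H]1OC(C)=O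
F11 | step 8 | (1R)-1-[(2R,3S)-3-acetoxy-2-(prop-1-en-2-yl)-2,3-dihydro-1-benzofuran-5-yl]ethyl 2-[bis(2,2,2-trifluoroethoxy)phosphoryl]propanoate (both epimers at the phosphonate-bearing carbon) | C=C(C)[C@H]1Oc2ccc([C@@H](C)OC(=O)C(C)P(=O)(OCC(F)(F)F)OCC(F)(F)F)cc2[C@@H]1OC(C)=O
F12 | step 8 | potassium 1-{(1R)-1-[(2R,3S)-3-acetoxy-2-(prop-1-en-2-yl)-2,3-dihydro-1-benzofuran-5-yl]ethoxy}-2-[bis(2,2,2-trifluoroethoxy)phosphoryl]-1-oxopropan-2-ide | C=C(C)[C@H]1Oc2ccc([C@@H](C)OC(=O)[C-](C)P(=O)(OCC(F)(F)F)OCC(F)(F)F)cc2[C@@H]1OC(C)=O.[K+]
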